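**Retrosynthetic overview**
1. Last bond: C10–O11 of the dihydropyran, closed on the unprotected enyne triol 22 by a zerovalent-palladium/benzoic-acid cycloisomerisation (alkyne → π-allyl, O–H addition); this sets C10 and the E-C8=C9 alkene.
2. Enyne 22 comes from aldehyde 17 by Z-selective iodo-olefination, Sonogashira coupling with dec-1-yne, acid unmasking and ketone reduction (C27).
3. The bridged lactone and the cyclopentane form together in an intramolecular Diels–Alder reaction of the 3,4-dioxygenated 2-pyrone 16 with its tethered (Z)-enal (sets C12, C16, C21, C22 from C18).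
4. Pyrone 13 comes from ester 6 and the dianion of α-PMB-oxy acetoacetate 10; C18 comes from chiral-pool chlorohydrin 1 (epoxide, then acetylide opening).
5. Ring order: 2-pyrone (consumed as diene) → cyclopentane and 2-oxabicyclo[2.2.2]octanone in one step → dihydropyran last.

Assumption: the SMILES is taken as the full definition of the target (10R,12S,16R,18R,21S,22R,27R, E-alkene, in the labels below); whichever enantiomer of the DACH-phenyl bisphosphine delivers the drawn C10 configuration is taken as the matched ligand in step 14; the route is a proposal and has not been run.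

Atom labels (target SMILES read left to right): C1–C7 heptyl; C8=C9; C10 = O–CH; O11; C12 = bridgehead C(O11)(C13)(C22)(C27); C13 = lactone C=O; O15 = lactone O; C16 = bridgehead C(O15)(C17)(C21)(C26); C17 = CH2; C18 = CH–O; C20 = CH2; C21, C22 = ring-fusion CH; C23=C24; C25 = CH3 on C24; C26 = CH2; C27 = CH–O.

**Step 1**
Reactants: 1 ethyl (3S)-4-chloro-3-hydroxybutanoate
Product: 2 ethyl 2-[(2S)-oxiran-2-yl]acetate
Conditions: Ag2O, Et2O, reflux, dark
Reagents that add atoms: none
Why: Halohydrin-to-epoxide closure (intramolecular Williamson etherification) under non-basic Ag2O avoids E1cB opening to the hydroxycrotonate, and the C18–O bond is untouched so the chiral-pool centre is retained.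

**Step 2**
Reactants: 2 ethyl 2-[(2S)-oxiran-2-yl]acetate; 3 3,3-diethoxyprop-1-yne
Product: 5 ethyl (3R)-7,7-diethoxy-3-hydroxyhept-5-ynoate, via lithium acetylide 4 (not isolated)
Conditions: 3, n-BuLi, THF, −78 °C; BF3·OEt2; then 2, −78 °C; aq. NH4Cl
Reagents that add atoms: none
Why: Yamaguchi–Hirao BF3-mediated alkynylation opens the epoxide at its CH2 terminus at −78 °C without touching the ester, so C18 keeps its configuration (the descriptor changes only through CIP priorities).

**Step 3**
Reactants: 5 ethyl (3R)-7,7-diethoxy-3-hydroxyhept-5-ynoate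
Product: 6 ethyl (3R)-3-[(tert-butyldimethylsilyl)oxy]-7,7-diethoxyhept-5-ynoate
Conditions: TBSCl, imidazole, DMF, rt
Reagents that add atoms: tert-butyldimethylsilyl chloride, CC(C)(C)[Si](C)(C)Cl
Why: Standard imidazole-promoted silylation of the secondary alcohol protects C18–OH for the dianion chemistry and supplies the bulky group that later biases the cycloaddition face.

**Step 4**
Reactants: 7 methyl 3-oxobutanoate
Product: 8 methyl 2-diazo-3-oxobutanoate
Conditions: 4-acetamidobenzenesulfonyl azide, Et3N, MeCN, 0 °C → rt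
Reagents that add atoms: 4-acetamidobenzenesulfonyl azide, CC(=O)Nc1ccc(cc1)S(=O)(=O)N=[N+]=[N-]
Why: Regitz diazo transfer to the active methylene of a β-keto ester is routine.

**Step 5**
Reactants: 8 methyl 2-diazo-3-oxobutanoate; 9 4-methoxybenzyl alcohol
Product: 10 methyl 2-[(4-methoxybenzyl)oxy]-3-oxobutanoate
Conditions: Rh2(OAc)4 (1 mol%), CH2Cl2, 40 °C
Reagents that add atoms: none
Why: Rhodium-carbenoid O–H insertion into the alcohol gives the α-alkoxy β-keto ester that carries the future O11 (as a PMB ether).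

**Step 6**
Reactants: 6 ethyl (3R)-3-[(tert-butyldimethylsilyl)oxy]-7,7-diethoxyhept-5-ynoate; 10 methyl 2-[(4-methoxybenzyl)oxy]-3-oxobutanoate
Product: 13 6-{(2R)-2-[(tert-butyldimethylsilyl)oxy]-6,6-diethoxyhex-4-yn-1-yl}-4-hydroxy-3-[(4-methoxybenzyl)oxy]-2H-pyran-2-one, via dilithium dianion 11 (not isolated), via triketo ester 12 (not isolated)
Conditions: 10 (2.5 equiv), LiN(i-Pr)2, THF, −78 → 0 °C; 6, −78 °C; aq. NH4Cl; then DBU, CH2Cl2, rt
Reagents that add atoms: none
Why: Huckin–Weiler γ-acylation (Claisen condensation) of the acetoacetate dianion by the ester, then DBU-mediated enol lactonisation of the 3,5-diketo ester, gives the 4-hydroxy-2-pyrone with O11 already on C12 and no stereocentre touched.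

**Step 7**
Reactants: 13 (4-hydroxy-2-pyrone)
Product: 14 6-{(2R)-2-[(tert-butyldimethylsilyl)oxy]-6,6-diethoxyhex-4-yn-1-yl}-4-methoxy-3-[(4-methoxybenzyl)oxy]-2H-pyran-2-one
Conditions: Me2SO4, K2CO3, acetone, rt
Reagents that add atoms: dimethyl sulfate, COS(=O)(=O)OC
Why: O-methylation of the vinylogous acid (as for 4-methoxy-6-methyl-2-pyrone) masks the future C27 ketone as a methyl enol ether and removes an acidic OH that could hydrogen-bond the dienophile into the endo mode.

**Step 8**
Reactants: 14 (alkynyl acetal pyrone)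
Product: 15 6-{(2R,4Z)-2-[(tert-butyldimethylsilyl)oxy]-6,6-diethoxyhex-4-en-1-yl}-4-methoxy-3-[(4-methoxybenzyl)oxy]-2H-pyran-2-one
Conditions: H2 (1 atm), Pd/CaCO3 poisoned with Pb(OAc)2, quinoline, EtOAc, rt
Reagents that add atoms: none
Why: Lindlar semi-hydrogenation gives the (Z)-alkene that becomes the cis C21/C22 relationship, leaving the pyrone and PMB ether intact.

**Step 9**
Reactants: 15 ((Z)-alkenyl acetal pyrone)
Product: 17 tricyclic aldehyde [2-oxabicyclo[2.2.2]oct-5-en-3-one C12–C13(=O)–O15–C16 with C26=C27(OMe); cyclopentane C16–C17–C18(OTBS)–C20–C21; C12–OPMB; C22–CHO; stereocentres as in the target], via (Z)-enal 16 (not isolated)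
Conditions: PPTS (cat.), acetone–H2O, 0 °C → rt; NaHCO3 work-up; then PhMe, 60 °C
Reagents that add atoms: water, O
Why: Mild acetal hydrolysis unveils (Z)-enal 16, which undergoes a normal-demand intramolecular Diels–Alder reaction with the electron-rich 2-pyrone (C16–C21 and C12–C22 bonds) in which the cis alkene fixes C20/CHO cis, the exo mode (substituents over the unsubstituted O15–C13=O side, away from C26–H and C27–OMe) places them syn to the lactone bridge, and the OTBS group sits on the convex face of the forming cyclopentane (trans to C21–C22), which selects the diene face and so sets C12 and C16.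

**Step 10**
Reactants: 17 (tricyclic aldehyde)
Product: 18 (Z)-vinyl iodide [as 17 with C22–CH=C(CH3)I in place of CHO; C22 cis to I]
Conditions: EtPPh3I, n-BuLi, THF, 0 °C; I2, −78 °C; NaN(SiMe3)2, −20 °C; then 17, −78 → −20 °C
Reagents that add atoms: ethyltriphenylphosphonium iodide, CC[P+](c1ccccc1)(c1ccccc1)c1ccccc1.[I-]; iodine, II
Why: Stork–Zhao-type α-iodo-ylide Wittig olefination gives the (Z)-2-iodoalkene under low-temperature kinetic control, fast enough at −78 °C not to epimerise C22.

**Step 11**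
Reactants: 18 ((Z)-vinyl iodide); 19 dec-1-yne
Product: 20 (Z)-enyne [as 18 with dec-1-yn-1-yl in place of iodine: C22–CH=C(CH3)–C≡C–C8H17]
Conditions: PdCl2(PPh3)2 (5 mol%), CuI (10 mol%), Et3N, THF, rt
Reagents that add atoms: none
Why: Sonogashira coupling proceeds with retention of the alkene geometry and tolerates the lactone, enol ether and silyl ether.

**Step 12**
Reactants: 20 ((Z)-enyne, fully protected)
Product: 21 keto diol [C12–OH; C27 ketone with C26H2; C18–OH; C22–(1Z)-2-methyldodec-1-en-3-yn-1-yl; stereocentres as in the target]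
Conditions: TFA–H2O (9:1), CH2Cl2, 0 °C → rt; used at once
Reagents that add atoms: water, O
Why: One acidolysis cleaves the PMB ether (benzylic cation), hydrolyses the methyl enol ether to the C27 ketone and removes the TBS group, and acidic conditions avoid β-elimination of the lactone carboxylate from the β-acyloxy ketone.

**Step 13**
Reactants: 21 (keto diol)
Product: 22 enyne triol [as 21 with C27 (R)-CH–OH]
Conditions: NaBH4, CeCl3·7H2O, MeOH, −78 °C
Reagents that add atoms: none
Why: Luche reduction delivers hydride to C27 from the face syn to the lactone bridge (the other face is shielded by the syn C21–H and C22–H of the carbocyclic bridge), giving the C27 alcohol pointing toward that bridge without touching the lactone.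

**Step 14**
Reactants: 22 (enyne triol)
Product: 24 CNP0127096.1 (target; 10R,12S,16R,18R,21S,22R,27R), via vinylallene 23 (not isolated)
Conditions: Pd2(dba)3·CHCl3 (2.5 mol%), DACH-phenyl Trost ligand (7.5 mol%, the enantiomer that delivers the (10R) product), PhCO2H (20 mol%), 1,4-dioxane (0.01 M), 70 °C
Reagents that add atoms: none
Why: Proposed new method: a palladium hydride formed from zerovalent palladium and benzoic acid hydropalladates the alkyne, β-hydride elimination gives vinylallene 23, re-addition of Pd–H to the central allene carbon gives a syn,syn-π-allyl (pentadienyl) palladium complex whose faces equilibrate by π–σ–π, and the tertiary C12–OH closes the six-membered ring at C10 anti to palladium in the ligand-matched diastereomer, setting C10 (R) and the E-C8=C9 alkene in a redox-neutral isomerisation in which only O11 can reach C10 (O28 would need a trans-bridged seven-membered ring); the closest known reaction type is the zerovalent-palladium/benzoic-acid intramolecular hydroalkoxylation of alkynes through allene and π-allyl intermediates, together with Trost-type asymmetric allylic etherification, neither of which has been shown for conjugated (Z)-enynes, tertiary bridgehead alcohols or dihydropyran formation.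

**Compound list**
1 | ethyl (3S)-4-chloro-3-hydroxybutanoate | CCOC(=O)C[C@H](O)CCl | starting material
2 | ethyl 2-[(2S)-oxiran-2-yl]acetate | CCOC(=O)C[C@H]1CO1 | intermediate
3 | 3,3-diethoxyprop-1-yne | C#CC(OCC)OCC | starting material
4 | lithium 3,3-diethoxyprop-1-yn-1-ide (not isolated) | [Li]C#CC(OCC)OCC | intermediate
5 | ethyl (3R)-7,7-diethoxy-3-hydroxyhept-5-ynoate | CCOC(=O)C[C@H](O)CC#CC(OCC)OCC | intermediate
6 | ethyl (3R)-3-[(tert-butyldimethylsilyl)oxy]-7,7-diethoxyhept-5-ynoate | CCOC(=O)C[C@H](O[Si](C)(C)C(C)(C)C)CC#CC(OCC)OCC | intermediate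
7 | methyl 3-oxobutanoate | COC(=O)CC(C)=O | starting material
8 | methyl 2-diazo-3-oxobutanoate | COC(=O)C(=[N+]=[N-])C(C)=O | intermediate
9 | 4-methoxybenzyl alcohol | COc1ccc(CO)cc1 | starting material
10 | methyl 2-[(4-methoxybenzyl)oxy]-3-oxobutanoate | COC(=O)C(OCc1ccc(OC)cc1)C(C)=O | intermediate
11 | dilithium C2,C4-dianion of 10 (not isolated) | [Li+].[Li+].COC(=O)[C-](OCc1ccc(OC)cc1)C(=O)[CH2-] | intermediate
12 | methyl (7R)-7-[(tert-butyldimethylsilyl)oxy]-11,11-diethoxy-2-[(4-methoxybenzyl)oxy]-3,5-dioxoundec-9-ynoate (not isolated) | COC(=O)C(OCc1ccc(OC)cc1)C(=O)CC(=O)C[C@H](O[Si](C)(C)C(C)(C)C)CC#CC(OCC)OCC | intermediate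
13 | 6-{(2R)-2-[(tert-butyldimethylsilyl)oxy]-6,6-diethoxyhex-4-yn-1-yl}-4-hydroxy-3-[(4-methoxybenzyl)oxy]-2H-pyran-2-one | O=C1OC(C[C@H](O[Si](C)(C)C(C)(C)C)CC#CC(OCC)OCC)=CC(O)=C1OCc2ccc(OC)cc2 | intermediate
14 | 6-{(2R)-2-[(tert-butyldimethylsilyl)oxy]-6,6-diethoxyhex-4-yn-1-yl}-4-methoxy-3-[(4-methoxybenzyl)oxy]-2H-pyran-2-one | O=C1OC(C[C@H](O[Si](C)(C)C(C)(C)C)CC#CC(OCC)OCC)=CC(OC)=C1OCc2ccc(OC)cc2 | intermediate
15 | 6-{(2R,4Z)-2-[(tert-butyldimethylsilyl)oxy]-6,6-diethoxyhex-4-en-1-yl}-4-methoxy-3-[(4-methoxybenzyl)oxy]-2H-pyran-2-one | O=C1OC(C[C@H](O[Si](C)(C)C(C)(C)C)C/C=C\C(OCC)OCC)=CC(OC)=C1OCc2ccc(OC)cc2 | intermediate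
16 | (2Z,5R)-5-[(tert-butyldimethylsilyl)oxy]-6-{4-methoxy-3-[(4-methoxybenzyl)oxy]-2-oxo-2H-pyran-6-yl}hex-2-enal (not isolated) | O=C1OC(C[C@H](O[Si](C)(C)C(C)(C)C)C/C=C\C=O)=CC(OC)=C1OCc2ccc(OC)cc2 | intermediate
17 | tricyclic aldehyde (Diels–Alder adduct; C12–OPMB, C27–OMe enol ether, C18–OTBS, C22–CHO) | COc1ccc(CO[C@@]23C(=O)O[C@]4(C[C@H](O[Si](C)(C)C(C)(C)C)C[C@H]4[C@H]2C=O)C=C3OC)cc1 | intermediate
18 | (Z)-vinyl iodide (C22–CH=C(CH3)I) | COc1ccc(CO[C@@]23C(=O)O[C@]4(C[C@H](O[Si](C)(C)C(C)(C)C)C[C@H]4[C@H]2/C=C(/C)I)C=C3OC)cc1 | intermediate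
19 | dec-1-yne | C#CCCCCCCCC | starting material
20 | protected (Z)-enyne | COc1ccc(CO[C@@]23C(=O)O[C@]4(C[C@H](O[Si](C)(C)C(C)(C)C)C[C@H]4[C@H]2/C=C(/C)C#CCCCCCCCC)C=C3OC)cc1 | intermediate
21 | keto diol (C12–OH, C27=O, C18–OH, enyne side chain) | O[C@@]23C(=O)O[C@]4(C[C@H](O)C[C@H]4[C@H]2/C=C(/C)C#CCCCCCCCC)CC3=O | intermediate
22 | enyne triol (C27 (R)-OH) | O[C@@]23C(=O)O[C@]4(C[C@H](O)C[C@H]4[C@H]2/C=C(/C)C#CCCCCCCCC)C[C@H]3O | intermediate
23 | vinylallene triol (side chain (1Z)-2-methyldodeca-1,3,4-trien-1-yl; not isolated) | O[C@@]23C(=O)O[C@]4(C[C@H](O)C[C@H]4[C@H]2/C=C(/C)C=C=CCCCCCCC)C[C@H]3O | intermediate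
24 | CNP0127096.1 (10R,12S,16R,18R,21S,22R,27R) | CCCCCCC/C=C/[C@H]1O[C@@]23C(=O)O[C@]4(C[C@H](O)C[C@H]4[C@H]2C=C1C)C[C@H]3O | target

**Step count**
Total steps: 14 (12 on the main line plus 2 for reagent 10). Longest linear sequence: 12 (steps 1–3 and 6–14).

**Three steps most likely to fail**

Step 6 (dianion acylation and pyrone closure). The risk is enolisation of ester 6 and β-elimination of the silyloxy group. The fallback replaces the Claisen acylation by aldol addition and oxidation. It sets out from 6, which is reduced with i-Bu2AlH (CH2Cl2, −78 °C) to (3R)-3-[(tert-butyldimethylsilyl)oxy]-7,7-diethoxyhept-5-ynal F1. Dianion 11 adds to it at −78 °C to give methyl (7R)-7-[(tert-butyldimethylsilyl)oxy]-11,11-diethoxy-5-hydroxy-2-[(4-methoxybenzyl)oxy]-3-oxoundec-9-ynoate F2 (C5 epimers). Dess–Martin periodinane oxidises this to triketo ester 12, and DBU closes 12 to pyrone 13, where the route is rejoined.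

Step 9 (intramolecular Diels–Alder). The risks are a poor exo/endo ratio, weak face control by the remote C18 centre, and Z-to-E drift of the enal; selectivity here is argued from sterics, not established. The fallback changes the cycloaddition to an anion-accelerated, catalyst-controlled reaction of the free 3-hydroxy-2-pyrone. It sets out from 15: DDQ (CH2Cl2, pH 7 buffer) removes the PMB group to give 6-{(2R,4Z)-2-[(tert-butyldimethylsilyl)oxy]-6,6-diethoxyhex-4-en-1-yl}-3-hydroxy-4-methoxy-2H-pyran-2-one F3. PPTS in wet acetone then liberates (2Z,5R)-5-[(tert-butyldimethylsilyl)oxy]-6-(3-hydroxy-4-methoxy-2-oxo-2H-pyran-6-yl)hex-2-enal F4, which is not isolated. It is treated at −20 °C with a cupreidine-type (6′-hydroxy cinchona) bifunctional base, a catalyst class known to give exo-selective, face-controlled Diels–Alder reactions of 3-hydroxy-2-pyrones, to give the C12-hydroxy tricyclic aldehyde F5. The same iodo-olefination (one extra equivalent of ylide for the free OH) gives the C12-hydroxy (Z)-vinyl iodide F6. Sonogashira coupling with 19 gives the C12-hydroxy (Z)-enyne F7, and TFA–H2O converts this to keto diol 21, where the route is rejoined.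

Step 14 (proposed new cycloisomerisation). The risks are diversion of the vinylallene (1,5-hydrogen shift, triene formation), poor nucleophilicity of the tertiary alcohol, and the wrong C10 epimer if the ligand does not override the substrate. The fallback uses the known divalent-palladium-catalysed syn-SN2′ cyclisation of a hydroxy allylic alcohol with 1,3-chirality transfer. It sets out from vinyl iodide 18: TFA–H2O gives the keto diol vinyl iodide F8, and Luche reduction gives the triol vinyl iodide F9. Separately, (R)-dec-1-yn-3-ol F10 (the slow-reacting enantiomer in a Candida antarctica lipase B/vinyl acetate resolution of commercial racemic dec-1-yn-3-ol) is hydroborated with pinacolborane and catalytic Cp2Zr(H)Cl to (R,E)-1-(4,4,5,5-tetramethyl-1,3,2-dioxaborolan-2-yl)dec-1-en-3-ol F11. Suzuki–Miyaura coupling of the iodide with the boronate (Pd(PPh3)4, K3PO4, THF–H2O) gives the (Z,E)-dienyl tetraol F12. PdCl2(MeCN)2 (THF, 0 °C) then delivers O11 to C10 on the face of the departing C8 hydroxyl, giving 24 with C10 (R) and the E-alkene, where the route is rejoined.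

**Further compounds**
F1 | step 6 | (3R)-3-[(tert-butyldimethylsilyl)oxy]-7,7-diethoxyhept-5-ynal | O=CC[C@H](O[Si](C)(C)C(C)(C)C)CC#CC(OCC)OCC
F2 | step 6 | methyl (7R)-7-[(tert-butyldimethylsilyl)oxy]-11,11-diethoxy-5-hydroxy-2-[(4-methoxybenzyl)oxy]-3-oxoundec-9-ynoate | COC(=O)C(OCc1ccc(OC)cc1)C(=O)CC(O)C[C@H](O[Si](C)(C)C(C)(C)C)CC#CC(OCC)OCC
F3 | step 9 | 6-{(2R,4Z)-2-[(tert-butyldimethylsilyl)oxy]-6,6-diethoxyhex-4-en-1-yl}-3-hydroxy-4-methoxy-2H-pyran-2-one | O=C1OC(C[C@H](O[Si](C)(C)C(C)(C)C)C/C=C\C(OCC)OCC)=CC(OC)=C1O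
F4 | step 9 | (2Z,5R)-5-[(tert-butyldimethylsilyl)oxy]-6-(3-hydroxy-4-methoxy-2-oxo-2H-pyran-6-yl)hex-2-enal | O=C1OC(C[C@H](O[Si](C)(C)C(C)(C)C)C/C=C\C=O)=CC(OC)=C1O
F5 | step 9 | C12-hydroxy tricyclic aldehyde (17 without PMB) | O[C@@]23C(=O)O[C@]4(C[C@H](O[Si](C)(C)C(C)(C)C)C[C@H]4[C@H]2C=O)C=C3OC
F6 | step 9 | C12-hydroxy (Z)-vinyl iodide (18 without PMB) | O[C@@]23C(=O)O[C@]4(C[C@H](O[Si](C)(C)C(C)(C)C)C[C@H]4[C@H]2/C=C(/C)I)C=C3OC
F7 | step 9 | C12-hydroxy (Z)-enyne (20 without PMB) | O[C@@]23C(=O)O[C@]4(C[C@H](O[Si](C)(C)C(C)(C)C)C[C@H]4[C@H]2/C=C(/C)C#CCCCCCCCC)C=C3OC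
F8 | step 14 | keto diol vinyl iodide | O[C@@]23C(=O)O[C@]4(C[C@H](O)C[C@H]4[C@H]2/C=C(/C)I)CC3=O
F9 | step 14 | triol vinyl iodide | O[C@@]23C(=O)O[C@]4(C[C@H](O)C[C@H]4[C@H]2/C=C(/C)I)C[C@H]3O
F10 | step 14 | (R)-dec-1-yn-3-ol | C#C[C@H](O)CCCCCCC
F11 | step 14 | (R,E)-1-(4,4,5,5-tetramethyl-1,3,2-dioxaborolan-2-yl)dec-1-en-3-ol | CCCCCCC[C@@H](O)/C=C/B1OC(C)(C)C(C)(C)O1
F12 | step 14 | (Z,E)-dienyl tetraol (C8 (R)-carbinol) | O[C@@]23C(=O)O[C@]4(C[C@H](O)C[C@H]4[C@H]2/C=C(/C)\C=C\[C@H](O)CCCCCCC)C[C@H]3O
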